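25 ⇒ bis(8-aminoquinoline) diamide 22 (steps 14 and 15): both carboxyl groups are carried as amides whose N,N-chelate directs nickel and is removed at the end.
Key disconnection: the CH2–CH= single bond between C4 (homoallylic CH2) and C3 (β-carbon of the acid that bears the 4-methylpent-3-enyl group) of the tridecadienedioic acid chain, made by amide-directed, nickel-catalysed alkylation of the cis β-C–H bond of the geometry-free acrylamide 4 with primary iodide 21.
Enabling feature: in each 2-alkylacrylic acid unit the carboxyl carbon and the β-CH2 carbon are cis on the trisubstituted C=C, so amide N, carbonyl C, Cα, Cβ and Ni can close a five-membered metallacycle only on the side that gives the Z alkene; the same reaction with bromide 8 sets the second Z acid (step 10).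
21 ⇐ acid 19 (carboxyl carbon excised by iododecarboxylation) ⇐ Johnson–Claisen rearrangement (E trisubstituted alkene) ⇐ aldehyde-selective isopropenylation of keto aldehyde 11 ⇐ (R)-limonene oxide 9 (stereocentre and isopropenyl group); both acrylamides come from methyl ketones (1 and 14) by enol triflation and aminocarbonylation.
Rings: none is formed; the furan is bought as 3-bromofuran 5, and the epoxide and cyclohexane rings of 9 are opened in step 5.

Key step: step 13

Remark: commercial (+)-limonene 1,2-oxide 9 is taken as the cis/trans epoxide mixture derived from (R)-limonene; both isomers converge on the same cleavage product in step 5.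

Step 1
Reactants: 1 6-methylhept-5-en-2-one
Product: 3 6-methylhepta-1,5-dien-2-yl trifluoromethanesulfonate, via lithium enolate 2 (not isolated)
Conditions: LiN(iPr)2, THF, −78 °C; then PhNTf2, −78 to 0 °C
Reagents that add atoms: N-phenylbis(trifluoromethanesulfonimide), O=S(=O)(N(c1ccccc1)S(=O)(=O)C(F)(F)F)C(F)(F)F
Why: The hindered lithium amide removes a methyl proton of the ketone under kinetic control at −78 °C and the terminal enolate is O-sulfonylated by PhNTf2 (kinetic enol triflate formation), leaving the trisubstituted alkene untouched.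

Step 2
Reactants: 3 6-methylhepta-1,5-dien-2-yl trifluoromethanesulfonate
Product: 4 6-methyl-2-methylidene-N-(quinolin-8-yl)hept-5-enamide
Conditions: CO (1 atm), 8-aminoquinoline, Pd(OAc)2 (5 mol %), Xantphos, Et3N, DMF, 70 °C
Reagents that add atoms: carbon monoxide, [C-]#[O+]; 8-aminoquinoline, Nc1cccc2cccnc12
Why: Oxidative addition of the alkenyl triflate to zerovalent palladium, CO insertion and attack of the primary amine of 8-aminoquinoline on the acylpalladium should give the 2-substituted acrylamide (palladium-catalysed aminocarbonylation), the wide-bite-angle Xantphos keeping the chelating amine from blocking the metal.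

Step 3
Reactants: 5 3-bromofuran
Product: 7 2-(furan-3-yl)ethan-1-ol, via furan-3-yllithium 6 (not isolated)
Conditions: n-BuLi, THF, −78 °C; then oxirane, BF3·OEt2, −78 °C
Reagents that add atoms: oxirane, C1CO1
Why: Bromine–lithium exchange at −78 °C gives furan-3-yllithium without equilibration to the 2-lithio isomer, and the BF3-activated oxirane is opened by the aryllithium to the two-carbon alcohol (Lewis acid-assisted epoxide opening).

Step 4
Reactants: 7 2-(furan-3-yl)ethan-1-ol
Product: 8 3-(2-bromoethyl)furan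
Conditions: CBr4, PPh3, CH2Cl2, 0 °C
Reagents that add atoms: carbon tetrabromide, BrC(Br)(Br)Br
Why: The Appel reaction turns the primary alcohol into the bromide under neutral conditions that the acid-sensitive furan tolerates.

Step 5
Reactants: 9 (+)-limonene 1,2-oxide [(4R); cis/trans mixture]
Product: 11 (3R)-6-oxo-3-(prop-1-en-2-yl)heptanal, via limonene-1,2-diol 10 (not isolated)
Conditions: H5IO6, THF/H2O, 0 to 25 °C
Reagents that add atoms: water, O
Why: Periodic acid hydrolyses the trisubstituted epoxide to the 1,2-diol and cleaves it in the same flask (glycol cleavage), which unveils the former ring alkene carbons as methyl ketone and aldehyde while the R stereocentre and the isopropenyl group are not involved.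

Step 6
Reactants: 11 (3R)-6-oxo-3-(prop-1-en-2-yl)heptanal
Product: 12 (5R)-7-hydroxy-8-methyl-5-(prop-1-en-2-yl)non-8-en-2-one (both C7 epimers)
Conditions: 2-bromopropene, CrCl2, NiCl2 (2 mol %), DMF, 25 °C
Reagents that add atoms: 2-bromopropene, C=C(C)Br
Why: The Nozaki–Hiyama–Kishi reaction adds the isopropenylchromium reagent to the aldehyde only and leaves the methyl ketone alone; the carbinol centre is formed without control, which does not matter because it becomes sp2 in step 7.

Step 7
Reactants: 12 (5R)-7-hydroxy-8-methyl-5-(prop-1-en-2-yl)non-8-en-2-one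
Product: 14 ethyl (4E,7R)-4-methyl-10-oxo-7-(prop-1-en-2-yl)undec-4-enoate, via ketene acetal 13 (not isolated)
Conditions: MeC(OEt)3, EtCO2H (cat.), 140 °C, EtOH distilled off; then 1 M HCl, THF, 25 °C
Reagents that add atoms: triethyl orthoacetate, CC(OCC)(OCC)OCC
Why: Johnson–Claisen rearrangement of the mixed ketene acetal through a chair transition state with the carbinol substituent equatorial should give the E trisubstituted alkene and adds the two-carbon ester arm, and the acidic work-up returns any ketal or enol ether formed at the methyl ketone.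

Step 8
Reactants: 14 ethyl (4E,7R)-4-methyl-10-oxo-7-(prop-1-en-2-yl)undec-4-enoate
Product: 16 ethyl (4E,7R)-4-methyl-7-(prop-1-en-2-yl)-10-[(trifluoromethanesulfonyl)oxy]undeca-4,10-dienoate, via lithium enolate 15 (not isolated)
Conditions: LiN(iPr)2 (1.05 equiv), THF, −78 °C; then PhNTf2, −78 to 0 °C
Reagents that add atoms: N-phenylbis(trifluoromethanesulfonimide), O=S(=O)(N(c1ccccc1)S(=O)(=O)C(F)(F)F)C(F)(F)F
Why: The methyl ketone is several pKa units more acidic than the ester and is deprotonated kinetically at its methyl group, so the terminal enolate can be trapped as the enol triflate (as in step 1) without touching the ester or the remote stereocentre.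

Step 9
Reactants: 16 ethyl (4E,7R)-4-methyl-7-(prop-1-en-2-yl)-10-[(trifluoromethanesulfonyl)oxy]undeca-4,10-dienoate
Product: 17 ethyl (4E,7R)-4-methyl-7-(prop-1-en-2-yl)-10-[(quinolin-8-yl)carbamoyl]undeca-4,10-dienoate
Conditions: CO (1 atm), 8-aminoquinoline, Pd(OAc)2 (5 mol %), Xantphos, Et3N, DMF, 70 °C
Reagents that add atoms: carbon monoxide, [C-]#[O+]; 8-aminoquinoline, Nc1cccc2cccnc12
Why: Palladium-catalysed aminocarbonylation as in step 2 converts the alkenyl triflate into the 2-substituted acrylamide that carries the directing group, and the saturated ester and the three alkenes are inert to these conditions.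

Step 10
Reactants: 17 ethyl (4E,7R)-4-methyl-7-(prop-1-en-2-yl)-10-[(quinolin-8-yl)carbamoyl]undeca-4,10-dienoate; 8 3-(2-bromoethyl)furan
Product: 18 ethyl (4E,7R,10Z)-13-(furan-3-yl)-4-methyl-7-(prop-1-en-2-yl)-10-[(quinolin-8-yl)carbamoyl]trideca-4,10-dienoate
Conditions: 8 (2 equiv), Ni(OTf)2 (10 mol %), PPh3 (20 mol %), Na2CO3, toluene, 140 °C
Reagents that add atoms: none
Why: In this nickel-catalysed, 8-aminoquinoline-directed alkylation the N,N-chelated nickel can cleave only the vinylic C–H bond cis to the carbonyl group (five-membered nickelacycle), so coupling with the primary bromide places the furylethyl chain cis to the amide and gives the Z alkene, after which no cis β-hydrogen remains for a second alkylation.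

Step 11
Reactants: 18 ethyl (4E,7R,10Z)-13-(furan-3-yl)-4-methyl-7-(prop-1-en-2-yl)-10-[(quinolin-8-yl)carbamoyl]trideca-4,10-dienoate
Product: 19 (4E,7R,10Z)-13-(furan-3-yl)-4-methyl-7-(prop-1-en-2-yl)-10-[(quinolin-8-yl)carbamoyl]trideca-4,10-dienoic acid
Conditions: LiOH, THF/H2O, 25 °C; then 1 M HCl to pH 3
Reagents that add atoms: lithium hydroxide, [Li+].[OH-]
Why: Hydroxide saponifies the unhindered saturated ethyl ester at room temperature while the secondary 8-aminoquinoline amide and the alkene geometries are unaffected (ester hydrolysis).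

Step 12
Reactants: 19 (4E,7R,10Z)-13-(furan-3-yl)-4-methyl-7-(prop-1-en-2-yl)-10-[(quinolin-8-yl)carbamoyl]trideca-4,10-dienoic acid
Product: 21 (2Z)-5-(furan-3-yl)-2-[(3R,5E)-8-iodo-6-methyl-3-(prop-1-en-2-yl)oct-5-en-1-yl]-N-(quinolin-8-yl)pent-2-enamide, via Barton ester 20 (not isolated)
Conditions: N-hydroxypyridine-2-thione, DCC, DMAP (cat.), CH2Cl2, 0 °C, dark; then CHI3, hν (tungsten lamp), 25 °C
Reagents that add atoms: iodoform, IC(I)I
Why: Barton decarboxylation: the thiohydroxamate ester fragments under visible light to CO2 and the primary alkyl radical, which takes iodine from iodoform faster than it can reach any of the remote alkenes, so the carboxyl carbon that the Claisen step brought in is excised and the chain ends in CH2I.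

Step 13
Reactants: 21 (2Z)-5-(furan-3-yl)-2-[(3R,5E)-8-iodo-6-methyl-3-(prop-1-en-2-yl)oct-5-en-1-yl]-N-(quinolin-8-yl)pent-2-enamide; 4 6-methyl-2-methylidene-N-(quinolin-8-yl)hept-5-enamide
Product: 22 (2Z,6E,9R,12Z)-12-[3-(furan-3-yl)propylidene]-6-methyl-2-(4-methylpent-3-en-1-yl)-9-(prop-1-en-2-yl)-N1,N13-di(quinolin-8-yl)trideca-2,6-dienediamide
Conditions: 4 (2 equiv), Ni(OTf)2 (10 mol %), PPh3 (20 mol %), Na2CO3, toluene, 140 °C
Reagents that add atoms: none
Why: The deprotonated 8-aminoquinoline amide of 4 binds divalent nickel through both nitrogens, and carbonate-assisted metalation then cleaves the one vinylic C–H bond that lies cis to the carbonyl group, closing a five-membered nickelacycle (Ni, amide N, carbonyl C, Cα, Cβ); iodide 21 is taken up at nickel (oxidative addition, or iodine abstraction and radical rebound, to a higher-valent alkylnickel), C(sp2)–C(sp3) reductive elimination forms the CH2–CH= bond, and protonation of the amide nitrogen frees the catalyst. The closest known reaction type is the nickel-catalysed, 8-aminoquinoline-directed alkylation of acrylamide and benzamide C–H bonds with unactivated primary alkyl halides. No ring of the product is closed and no stereocentre is created; the new stereo-element is the trisubstituted double bond, whose Z geometry (alkyl chain cis to the amide carbon) is dictated by the chelate because the trans C–H bond cannot reach the metal. The step needs site selectivity, monoalkylation and chemoselectivity between the two amides: 4 has a single cis β-hydrogen, the product has none left, and the amide already present in 21 carries no cis β-hydrogen at all, so only the intended C–H bond can react. The R stereocentre, the E alkene, the Z amide of 21 and the furan are spectators, and the excess of the cheap acrylamide 4 compensates for any iodide lost by elimination.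

Step 14
Reactants: 22 (2Z,6E,9R,12Z)-12-[3-(furan-3-yl)propylidene]-6-methyl-2-(4-methylpent-3-en-1-yl)-9-(prop-1-en-2-yl)-N1,N13-di(quinolin-8-yl)trideca-2,6-dienediamide
Product: 23 (2Z,6E,9R,12Z)-N1,N13-bis(tert-butoxycarbonyl)-12-[3-(furan-3-yl)propylidene]-6-methyl-2-(4-methylpent-3-en-1-yl)-9-(prop-1-en-2-yl)-N1,N13-di(quinolin-8-yl)trideca-2,6-dienediamide
Conditions: Boc2O, DMAP, MeCN, 50 °C
Reagents that add atoms: di-tert-butyl dicarbonate, CC(C)(C)OC(=O)OC(=O)OC(C)(C)C
Why: DMAP-catalysed acylation of each amide nitrogen with Boc2O gives twisted N-acyl carbamates whose acyl C–N bonds are activated for mild cleavage (amide activation), and nothing else in the molecule is acylated.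

Step 15
Reactants: 23 (2Z,6E,9R,12Z)-N1,N13-bis(tert-butoxycarbonyl)-12-[3-(furan-3-yl)propylidene]-6-methyl-2-(4-methylpent-3-en-1-yl)-9-(prop-1-en-2-yl)-N1,N13-di(quinolin-8-yl)trideca-2,6-dienediamide
Product: 25 (2Z,6E,9R,12Z)-12-[3-(furan-3-yl)propylidene]-6-methyl-2-(4-methylpent-3-en-1-yl)-9-(prop-1-en-2-yl)trideca-2,6-dienedioic acid, via bis(peroxy acid) 24 (not isolated)
Conditions: LiOH, H2O2, THF/H2O, 0 °C; then Na2SO3; then 1 M HCl to pH 3
Reagents that add atoms: hydrogen peroxide, OO
Why: Hydroperoxide anion attacks the acyl carbonyl of each N-acyl carbamate in preference to the hindered carbamate carbonyl (as in the cleavage of N-acyloxazolidinones), and sulfite reduces the peroxy acids to the two carboxylic acids without a pathway for Z to E isomerisation.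

Compound list
1 | 6-methylhept-5-en-2-one (sulcatone) | CC(=O)CCC=C(C)C | starting material
2 | lithium 6-methylhepta-1,5-dien-2-olate | [Li+].[O-]C(=C)CCC=C(C)C | intermediate
3 | 6-methylhepta-1,5-dien-2-yl trifluoromethanesulfonate | C=C(CCC=C(C)C)OS(=O)(=O)C(F)(F)F | intermediate
4 | 6-methyl-2-methylidene-N-(quinolin-8-yl)hept-5-enamide | C=C(CCC=C(C)C)C(=O)Nc1cccc2cccnc12 | intermediate
5 | 3-bromofuran | Brc1ccoc1 | starting material
6 | furan-3-yllithium | [Li]c1ccoc1 | intermediate
7 | 2-(furan-3-yl)ethan-1-ol | OCCc1ccoc1 | intermediate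
8 | 3-(2-bromoethyl)furan | BrCCc1ccoc1 | intermediate
9 | (+)-limonene 1,2-oxide, (4R)-1-methyl-4-(prop-1-en-2-yl)-7-oxabicyclo[4.1.0]heptane, cis/trans mixture at the epoxide | CC12OC1C[C@@H](CC2)C(C)=C | starting material
10 | (4R)-1-methyl-4-(prop-1-en-2-yl)cyclohexane-1,2-diol (limonene-1,2-diol) | CC1(O)C(O)C[C@@H](CC1)C(C)=C | intermediate
11 | (3R)-6-oxo-3-(prop-1-en-2-yl)heptanal | C=C(C)[C@@H](CC=O)CCC(C)=O | intermediate
12 | (5R)-7-hydroxy-8-methyl-5-(prop-1-en-2-yl)non-8-en-2-one, both C7 epimers | C=C(C)[C@@H](CC(O)C(C)=C)CCC(C)=O | intermediate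
13 | (5R)-7-[(1-ethoxyethenyl)oxy]-8-methyl-5-(prop-1-en-2-yl)non-8-en-2-one (ketene acetal) | C=C(C)[C@@H](CC(OC(=C)OCC)C(C)=C)CCC(C)=O | intermediate
14 | ethyl (4E,7R)-4-methyl-10-oxo-7-(prop-1-en-2-yl)undec-4-enoate | C=C(C)[C@@H](C/C=C(\C)CCC(=O)OCC)CCC(C)=O | intermediate
15 | lithium (5R,7E)-11-ethoxy-8-methyl-11-oxo-5-(prop-1-en-2-yl)undeca-1,7-dien-2-olate | C=C(C)[C@@H](C/C=C(\C)CCC(=O)OCC)CCC(=C)[O-].[Li+] | intermediate
16 | ethyl (4E,7R)-4-methyl-7-(prop-1-en-2-yl)-10-[(trifluoromethanesulfonyl)oxy]undeca-4,10-dienoate | C=C(C)[C@@H](C/C=C(\C)CCC(=O)OCC)CCC(=C)OS(=O)(=O)C(F)(F)F | intermediate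
17 | ethyl (4E,7R)-4-methyl-7-(prop-1-en-2-yl)-10-[(quinolin-8-yl)carbamoyl]undeca-4,10-dienoate | C=C(C)[C@@H](C/C=C(\C)CCC(=O)OCC)CCC(=C)C(=O)Nc1cccc2cccnc12 | intermediate
18 | ethyl (4E,7R,10Z)-13-(furan-3-yl)-4-methyl-7-(prop-1-en-2-yl)-10-[(quinolin-8-yl)carbamoyl]trideca-4,10-dienoate (amide carbon cis to the furylethyl chain) | C=C(C)[C@@H](C/C=C(\C)CCC(=O)OCC)CC/C(=C/CCc1ccoc1)C(=O)Nc1cccc2cccnc12 | intermediate
19 | (4E,7R,10Z)-13-(furan-3-yl)-4-methyl-7-(prop-1-en-2-yl)-10-[(quinolin-8-yl)carbamoyl]trideca-4,10-dienoic acid | C=C(C)[C@@H](C/C=C(\C)CCC(=O)O)CC/C(=C/CCc1ccoc1)C(=O)Nc1cccc2cccnc12 | intermediate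
20 | 2-sulfanylidenepyridin-1(2H)-yl ester of 19 (Barton ester) | C=C(C)[C@@H](C/C=C(\C)CCC(=O)ON1C=CC=CC1=S)CC/C(=C/CCc1ccoc1)C(=O)Nc1cccc2cccnc12 | intermediate
21 | (2Z)-5-(furan-3-yl)-2-[(3R,5E)-8-iodo-6-methyl-3-(prop-1-en-2-yl)oct-5-en-1-yl]-N-(quinolin-8-yl)pent-2-enamide | C=C(C)[C@@H](C/C=C(\C)CCI)CC/C(=C/CCc1ccoc1)C(=O)Nc1cccc2cccnc12 | intermediate
22 | (2Z,6E,9R,12Z)-12-[3-(furan-3-yl)propylidene]-6-methyl-2-(4-methylpent-3-en-1-yl)-9-(prop-1-en-2-yl)-N1,N13-di(quinolin-8-yl)trideca-2,6-dienediamide (each amide carbon cis to its β-CH2) | C=C(C)[C@@H](C/C=C(\C)CC/C=C(/CCC=C(C)C)C(=O)Nc1cccc2cccnc12)CC/C(=C/CCc1ccoc1)C(=O)Nc1cccc2cccnc12 | intermediate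
23 | N1,N13-bis(tert-butoxycarbonyl) derivative of 22 | C=C(C)[C@@H](C/C=C(\C)CC/C=C(/CCC=C(C)C)C(=O)N(C(=O)OC(C)(C)C)c1cccc2cccnc12)CC/C(=C/CCc1ccoc1)C(=O)N(C(=O)OC(C)(C)C)c1cccc2cccnc12 | intermediate
24 | (2Z,6E,9R,12Z)-12-[3-(furan-3-yl)propylidene]-6-methyl-2-(4-methylpent-3-en-1-yl)-9-(prop-1-en-2-yl)trideca-2,6-dienediperoxoic acid | C=C(C)[C@@H](C/C=C(\C)CC/C=C(/CCC=C(C)C)C(=O)OO)CC/C(=C/CCc1ccoc1)C(=O)OO | intermediate
25 | (2Z,6E,9R,12Z)-12-[3-(furan-3-yl)propylidene]-6-methyl-2-(4-methylpent-3-en-1-yl)-9-(prop-1-en-2-yl)trideca-2,6-dienedioic acid (CNP0235727.1; each carboxyl group cis to its β-CH2) | C=C(C)[C@@H](C/C=C(\C)CC/C=C(/CCC=C(C)C)C(=O)O)CC/C(=C/CCc1ccoc1)C(=O)O | target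

Total step count: 15.
Longest linear sequence: 11 steps (9 to 25, steps 5 to 15).

Steps most likely to fail

Step 13 (key alkylation). At 140 °C the homoallylic iodide may lose HI to the 1,3-diene, either by base or by β-hydride elimination at nickel. A nickel hydride formed in this way may move the 1,1-disubstituted double bond of 4, or the isopropenyl double bond, into conjugation; the latter would erase the stereocentre. The Z amide may also partly isomerise. The fallback sets out from 21 and comes back at 22; it replaces the C–H functionalisation by a stereoretentive Negishi coupling with a preformed Z iodoalkene. 4-Methylpent-3-en-1-ylmagnesium bromide F1 (from commercial 5-bromo-2-methylpent-2-ene and Mg) adds anti across propargyl alcohol under CuI catalysis to give the cyclic alkenylmagnesium alkoxide F2, in which the alkoxide holds magnesium cis to the CH2O group. Quenching with I2 gives (2Z)-3-iodo-2-(4-methylpent-3-en-1-yl)prop-2-en-1-ol F3. MnO2 gives (2Z)-3-iodo-2-(4-methylpent-3-en-1-yl)prop-2-enal F4, and buffered NaClO2 with 2-methylbut-2-ene gives (2Z)-3-iodo-2-(4-methylpent-3-en-1-yl)prop-2-enoic acid F5. Coupling with 8-aminoquinoline (EDC, DMAP) gives (2Z)-3-iodo-2-(4-methylpent-3-en-1-yl)-N-(quinolin-8-yl)prop-2-enamide F6. Iodide 21 is converted with zinc dust and LiCl in THF into the alkylzinc iodide F7, which should tolerate the amide N–H groups, and F7 and F6 are coupled with Pd(dppf)Cl2 at 40 °C to give 22 with retention of the Z geometry.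

Step 15 (removal of both auxiliaries). Hydroperoxide may attack the carbamate carbonyl and return the amide, or add in conjugate fashion to the activated Z-enoyl groups. Acyl transfer at the two hindered centres may stall at the mono-acid, and prolonged exposure to base may erode the Z geometry. The fallback sets out from 23 and comes back at 25; it uses transesterification followed by neutral ester cleavage. K2CO3 in MeOH at 0 °C should convert 23 into dimethyl (2Z,6E,9R,12Z)-12-[3-(furan-3-yl)propylidene]-6-methyl-2-(4-methylpent-3-en-1-yl)-9-(prop-1-en-2-yl)trideca-2,6-dienedioate F8, and Me3SnOH in 1,2-dichloroethane at 70 °C should hydrolyse F8 to 25.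

Step 12 (iododecarboxylation). The primary radical may recombine with the thiohydroxamate to the 2-pyridyl sulfide before iodine transfer. The diiodomethyl chain carrier may add to the isopropenyl group, and thiyl radicals may scramble the alkene geometry. The fallback sets out from 19 and comes back at 21; it uses a redox-active ester in place of the thiohydroxamate. Acid 19 is esterified with N-hydroxyphthalimide (DIC, DMAP) to the 1,3-dioxoisoindolin-2-yl ester of 19 F9. Irradiation of F9 at 456 nm with LiI and catalytic PPh3 in acetone should give 21 by photoinduced electron transfer within the iodide–phosphine–phthalimide charge-transfer complex, a non-chain process without a thiyl radical.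

Further compounds
F1 | step 13 | 4-methylpent-3-en-1-ylmagnesium bromide | CC(C)=CCC[Mg]Br
F2 | step 13 | 4-(4-methylpent-3-en-1-yl)-2,5-dihydro-1,2-oxamagnesole (cyclic alkenylmagnesium alkoxide) | CC(C)=CCCC1=C[Mg]OC1
F3 | step 13 | (2Z)-3-iodo-2-(4-methylpent-3-en-1-yl)prop-2-en-1-ol | OC/C(CCC=C(C)C)=C\I
F4 | step 13 | (2Z)-3-iodo-2-(4-methylpent-3-en-1-yl)prop-2-enal | O=C/C(CCC=C(C)C)=C\I
F5 | step 13 | (2Z)-3-iodo-2-(4-methylpent-3-en-1-yl)prop-2-enoic acid | OC(=O)/C(CCC=C(C)C)=C\I
F6 | step 13 | (2Z)-3-iodo-2-(4-methylpent-3-en-1-yl)-N-(quinolin-8-yl)prop-2-enamide | O=C(Nc1cccc2cccnc12)/C(CCC=C(C)C)=C\I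
F7 | step 13 | iodo{(3E,6R,9Z)-12-(furan-3-yl)-3-methyl-6-(prop-1-en-2-yl)-9-[(quinolin-8-yl)carbamoyl]dodeca-3,9-dien-1-yl}zinc | C=C(C)[C@@H](C/C=C(\C)CC[Zn]I)CC/C(=C/CCc1ccoc1)C(=O)Nc1cccc2cccnc12
F8 | step 15 | dimethyl (2Z,6E,9R,12Z)-12-[3-(furan-3-yl)propylidene]-6-methyl-2-(4-methylpent-3-en-1-yl)-9-(prop-1-en-2-yl)trideca-2,6-dienedioate | C=C(C)[C@@H](C/C=C(\C)CC/C=C(/CCC=C(C)C)C(=O)OC)CC/C(=C/CCc1ccoc1)C(=O)OC
F9 | step 12 | 1,3-dioxoisoindolin-2-yl (4E,7R,10Z)-13-(furan-3-yl)-4-methyl-7-(prop-1-en-2-yl)-10-[(quinolin-8-yl)carbamoyl]trideca-4,10-dienoate | C=C(C)[C@@H](C/C=C(\C)CCC(=O)ON1C(=O)c2ccccc2C1=O)CC/C(=C/CCc1ccoc1)C(=O)Nc1cccc2cccnc12
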